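**Retrosynthetic overview**
1. The hexamer (two butanoylfilicinic end rings, four butanoylphloroglucinol rings, five CH2 bridges; achiral) is cut last at the two aryl–CH2 bonds beside the outer aromatic rings. This gives a central diarylmethane carrying two CH2NMe2 groups and two molecules of an end-ring–CH2–aryl dimer.
2. The dimer is not made by a mixed formaldehyde coupling. Its dearomatised end ring is built onto the bridge by one [4+2] double Claisen annulation of two lactones: the C-3 enolate of a 6-butanoylchroman-2-one (two ring carbons) and 3,3-dimethyl-6-propylpyran-2,4-dione (four ring carbons). The new ring bonds are (bridge-bearing carbon)–(C–OH carbon beside CMe2) and (ring C=O carbon)–(butanoyl-bearing carbon).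
3. Enabling feature: the end-ring C=O carbon, the bridge-bearing carbon next to it, the bridge CH2 and the ortho phenol oxygen of the neighbouring aromatic ring are the O–C(=O)–CH–CH2–aryl atoms of a chroman-2-one. The butanoyl oxygen and carbonyl carbon, the butanoyl-bearing carbon, the C–OH carbon, the CMe2 carbon and the second C–OH carbon are the ring atoms of a pyran-2,4-dione enol lactone. Both lactone rings are absent from the target and are opened in the key step, which returns the phenol and the butanoyl C=O; the proton-free CMe2 carbon keeps the acyl donor from enolising.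
4. Ring order: aromatic rings from phloroglucinol → temporary chromanone ring (step 2) → temporary pyrandione ring (step 6) → filicinic carbocycle (step 7) → bridges of the central rings (steps 8–10).

Key step: step 7

Remark: all keto/enol forms are drawn in the tautomer of the given structure, and the target has no stereocentre. In step 2, closure onto the other neighbouring OH would give the 8-butanoyl lactone, which delivers the same atoms to the same positions in step 7; the route is written for the 6-butanoyl isomer.

**Step 1**
Reactants: 1 phloroglucinol (benzene-1,3,5-triol); 2 butanoyl chloride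
Product: 3 1-(2,4,6-trihydroxyphenyl)butan-1-one (butanoylphloroglucinol)
Conditions: AlCl3 (3.5 equiv), CH2Cl2–MeNO2, 0 °C → rt; ice/aq. HCl
Reagents that add atoms: none
Why: Friedel–Crafts acylation of the threefold-activated arene should stop after one acyl group because the chelated ketone deactivates the ring, and the symmetry of 1 allows only one product.

**Step 2**
Reactants: 3 butanoylphloroglucinol; 4 acrylic acid
Product: 6 6-butanoyl-5,7-dihydroxychroman-2-one, via arylpropanoic acid 5 (not isolated)
Conditions: 4 (1.1 equiv), Amberlyst-15, toluene–1,4-dioxane, reflux, Dean–Stark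
Reagents that add atoms: none
Why: Acid-catalysed Friedel–Crafts-type hydroarylation (conjugate alkylation) of acrylic acid at one of the two equivalent free ring carbons should give acid 5, which lactonises under water removal onto the neighbouring non-chelated OH, the acyloxy oxygen and the ketone then deactivating the last ring position against a second addition.

**Step 3**
Reactants: 6 6-butanoyl-5,7-dihydroxychroman-2-one
Product: 7 6-butanoyl-5,7-bis(tert-butyldimethylsilyloxy)chroman-2-one
Conditions: TBSOTf (2.4 equiv), 2,6-lutidine (3 equiv), CH2Cl2, −78 → 0 °C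
Reagents that add atoms: tert-butyldimethylsilyl trifluoromethanesulfonate, CC(C)(C)[Si](C)(C)OS(=O)(=O)C(F)(F)F
Why: Standard silyl ether formation with the triflate and a hindered non-nucleophilic base should cap both acidic phenols while leaving the base-labile aryl lactone closed, and the two bulky ortho silyl ethers also shield the ketone for step 7.

**Step 4**
Reactants: 8 tert-butyl 3-oxobutanoate (tert-butyl acetoacetate)
Product: 9 tert-butyl 2,2-dimethyl-3-oxobutanoate
Conditions: MeI (2.5 equiv), K2CO3, DMF, rt → 40 °C
Reagents that add atoms: iodomethane, CI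
Why: Exhaustive C-alkylation of the β-keto ester (acetoacetic ester alkylation) installs the quaternary gem-dimethyl carbon before any ring exists, so no dearomatising methylation is needed.

**Step 5**
Reactants: 9 tert-butyl 2,2-dimethyl-3-oxobutanoate (2 equiv); 2 butanoyl chloride
Product: 10 tert-butyl 2,2-dimethyl-3,5-dioxooctanoate
Conditions: LiN(SiMe3)2 (2.1 equiv), toluene–THF, −78 °C; then 2 (1.0 equiv), −78 → 0 °C; aq. HCl
Reagents that add atoms: none
Why: Claisen-type C-acylation of the kinetic lithium enolate of the methyl ketone (the only enolisable position of 9) by the acid chloride should give the β-diketone, the second equivalent of enolate serving as base for the more acidic product.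

**Step 6**
Reactants: 10 tert-butyl 2,2-dimethyl-3,5-dioxooctanoate
Product: 12 3,3-dimethyl-6-propyl-2H-pyran-2,4(3H)-dione, via diketo acid 11 (not isolated)
Conditions: CF3CO2H–(CF3CO)2O, CH2Cl2, 0 °C → rt
Reagents that add atoms: none
Why: Acidolysis of the tert-butyl ester and activation of acid 11 as a mixed trifluoroacetic anhydride should lead to 6-exo-trig O-acylation by the enol of the 5-ketone (enol lactonisation, the known cyclisation of tert-butyl 3,5-dioxoalkanoates to pyranones), the quaternary carbon stopping the product at the non-aromatic 2,4-dione.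

**Step 7**
Reactants: 7 6-butanoyl-5,7-bis(tert-butyldimethylsilyloxy)chroman-2-one; 12 3,3-dimethyl-6-propyl-2H-pyran-2,4(3H)-dione
Product: 15 2-butanoyl-6-[(3-butanoyl-2,4,6-trihydroxyphenyl)methyl]-3,5-dihydroxy-4,4-dimethylcyclohexa-2,5-dien-1-one, via β-keto lactone 13 (not isolated), via bis-silyl ether 14 (not isolated)
Conditions: LiN(SiMe3)2 (1.05 equiv), THF, −78 °C; 12 (1.1 equiv), −78 → 40 °C; then HF·pyridine, 0 °C → rt
Reagents that add atoms: none
Why: Proposed new method: LiN(SiMe3)2 removes the C-3 proton of aryl lactone 7, the enolate carbon attacks the enol-lactone carbonyl C-2 of 12 (a vinylogous anhydride) and opens it to the lithium β-diketonate of 13 (first C–C bond); on warming the diketonate carbon (former C-5 of 12) attacks the now β-keto-activated aryl lactone carbonyl, the phenoxide leaves and the acylfilicinic ring of 14 closes (second C–C bond) with release of the third phenol, after which HF·pyridine removes both silyl groups. The closest known reaction types are the acylation of enolates by enol lactones (first stage of the Fujimoto–Belleau reaction), the crossed Claisen condensation and the Dieckmann-type cyclisation of 2,2-dimethyl-3,5-dioxo esters to filicinic acids. The carbocycle closes by 6-exo-trig attack of the diketonate carbon on the lactone carbonyl, and the two lactone rings are opened, not closed. No stereocentre results, since C-3 of 13 forms racemic and becomes an enol carbon in 14. The step needs (a) deprotonation at the lactone α-carbon and not at the butanoyl α-carbon, expected from the higher acidity of the aryl δ-lactone and from the two ortho silyl ethers that twist and shield the ketone, (b) attack at the lactone carbonyl of 12 and not at its vinylogous C-6 or its C-4 ketone, favoured for a hard lithium enolate at −78 °C, and (c) C- and not O-closure, expected because O-acylation gives an enol ester that reverts whereas C-acylation ends in the stabilised trione anion and only the diketonate carbon reaches the lactone carbonyl through a six-membered transition state. The CMe2 carbon of 12 bears no proton, so the acyl donor cannot enolise or form a ketene, and one equivalent of base is passed along the cascade from enolate to diketonate to trione anion.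

**Step 8**
Reactants: 3 butanoylphloroglucinol (two molecules, used in excess)
Product: 17 bis(3-butanoyl-2,4,6-trihydroxyphenyl)methane, via hydroxymethyl phenol 16 (not isolated)
Conditions: 3 (3 equiv), 37% aq. CH2O (1 equiv), dilute aq. KOH, 0 °C, short reaction time; then aq. HCl
Reagents that add atoms: formaldehyde, C=O
Why: Base-mediated hydroxymethylation of the phenoxide (Lederer–Manasse reaction) should give 16, which alkylates a second phenoxide carbon with loss of water (the classical formaldehyde condensation to methylenebis(acylphloroglucinols)), the excess of 3 suppressing chain growth.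

**Step 9**
Reactants: 17 bis(3-butanoyl-2,4,6-trihydroxyphenyl)methane
Product: 18 bis[3-butanoyl-5-(dimethylaminomethyl)-2,4,6-trihydroxyphenyl]methane
Conditions: CH2(NMe2)2 (2.2 equiv), 1,4-dioxane, 0 °C → rt
Reagents that add atoms: N,N,N′,N′-tetramethylmethanediamine, CN(C)CN(C)C
Why: The phenolic Mannich reaction with the preformed aminal should aminomethylate the single free nucleophilic carbon of each ring, so over-reaction is impossible and no free formaldehyde is present to extend the chain.

**Step 10**
Reactants: 18 bis-Mannich base; 15 end-ring–CH2–aryl dimer (two molecules)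
Product: 20 target CNP0237140.0, via mono-adduct 19 (not isolated)
Conditions: 15 (2.1 equiv), 1,4-dioxane, 80 °C, Ar
Reagents that add atoms: none
Why: Mannich-base alkylation of phenols (loss of dimethylamine assisted by the ortho-OH and by the acidic enol of 15, then conjugate addition of the arene carbon) should join each end of 18 to the only free aromatic carbon of 15, and since 18 has no free ring carbon and 15 has exactly one, the 2:1 union through 19 is the only irreversible C-alkylation open.

**Compound list**
1 | phloroglucinol (benzene-1,3,5-triol) | Oc1cc(O)cc(O)c1 | starting material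
2 | butanoyl chloride | CCCC(=O)Cl | starting material
3 | 1-(2,4,6-trihydroxyphenyl)butan-1-one | CCCC(=O)c1c(O)cc(O)cc1O | intermediate
4 | acrylic acid | C=CC(=O)O | starting material
5 | 3-(3-butanoyl-2,4,6-trihydroxyphenyl)propanoic acid | CCCC(=O)c1c(O)cc(O)c(CCC(=O)O)c1O | intermediate
6 | 6-butanoyl-5,7-dihydroxychroman-2-one | CCCC(=O)c1c(O)cc2OC(=O)CCc2c1O | intermediate
7 | 6-butanoyl-5,7-bis(tert-butyldimethylsilyloxy)chroman-2-one | CCCC(=O)c1c(O[Si](C)(C)C(C)(C)C)cc2OC(=O)CCc2c1O[Si](C)(C)C(C)(C)C | intermediate
8 | tert-butyl 3-oxobutanoate | CC(=O)CC(=O)OC(C)(C)C | starting material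
9 | tert-butyl 2,2-dimethyl-3-oxobutanoate | CC(=O)C(C)(C)C(=O)OC(C)(C)C | intermediate
10 | tert-butyl 2,2-dimethyl-3,5-dioxooctanoate | CCCC(=O)CC(=O)C(C)(C)C(=O)OC(C)(C)C | intermediate
11 | 2,2-dimethyl-3,5-dioxooctanoic acid | CCCC(=O)CC(=O)C(C)(C)C(=O)O | intermediate
12 | 3,3-dimethyl-6-propyl-2H-pyran-2,4(3H)-dione | CCCC1=CC(=O)C(C)(C)C(=O)O1 | intermediate
13 | 6-butanoyl-5,7-bis(tert-butyldimethylsilyloxy)-3-(2,2-dimethyl-3,5-dioxooctanoyl)chroman-2-one (racemic at C-3) | CCCC(=O)CC(=O)C(C)(C)C(=O)C1Cc2c(O[Si](C)(C)C(C)(C)C)c(C(=O)CCC)c(O[Si](C)(C)C(C)(C)C)cc2OC1=O | intermediate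
14 | 2-butanoyl-6-{[3-butanoyl-2,4-bis(tert-butyldimethylsilyloxy)-6-hydroxyphenyl]methyl}-3,5-dihydroxy-4,4-dimethylcyclohexa-2,5-dien-1-one | CCCC(=O)C1=C(O)C(C)(C)C(O)=C(Cc2c(O)cc(O[Si](C)(C)C(C)(C)C)c(C(=O)CCC)c2O[Si](C)(C)C(C)(C)C)C1=O | intermediate
15 | 2-butanoyl-6-[(3-butanoyl-2,4,6-trihydroxyphenyl)methyl]-3,5-dihydroxy-4,4-dimethylcyclohexa-2,5-dien-1-one | CCCC(=O)C1=C(O)C(C)(C)C(O)=C(Cc2c(O)cc(O)c(C(=O)CCC)c2O)C1=O | intermediate
16 | 1-[2,4,6-trihydroxy-3-(hydroxymethyl)phenyl]butan-1-one | CCCC(=O)c1c(O)cc(O)c(CO)c1O | intermediate
17 | bis(3-butanoyl-2,4,6-trihydroxyphenyl)methane | CCCC(=O)c1c(O)cc(O)c(Cc2c(O)cc(O)c(C(=O)CCC)c2O)c1O | intermediate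
18 | bis[3-butanoyl-5-(dimethylaminomethyl)-2,4,6-trihydroxyphenyl]methane | CCCC(=O)c1c(O)c(CN(C)C)c(O)c(Cc2c(O)c(CN(C)C)c(O)c(C(=O)CCC)c2O)c1O | intermediate
19 | mono-adduct: end ring–CH2–aryl–CH2–aryl–CH2–aryl–CH2NMe2 | CCCC(=O)C1=C(O)C(C)(C)C(O)=C(Cc2c(O)c(Cc3c(O)c(Cc4c(O)c(CN(C)C)c(O)c(C(=O)CCC)c4O)c(O)c(C(=O)CCC)c3O)c(O)c(C(=O)CCC)c2O)C1=O | intermediate
20 | CNP0237140.0 | CCCC(=O)C1=C(O)C(C)(C)C(O)=C(Cc2c(O)c(Cc3c(O)c(Cc4c(O)c(Cc5c(O)c(CC6=C(O)C(C)(C)C(O)=C(C(=O)CCC)C6=O)c(O)c(C(=O)CCC)c5O)c(O)c(C(=O)CCC)c4O)c(O)c(C(=O)CCC)c3O)c(O)c(C(=O)CCC)c2O)C1=O | target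

**Step count and risks**
Total step count: 10. Longest linear sequence: 5 steps (steps 1, 2, 3, 7, 10; the pyrandione branch, steps 4, 5, 6, 7, 10, is equally long).

Steps most likely to fail:

1. Step 7 (proposed new method). The lactone enolate may be quenched by proton transfer from the propyl α-CH2 of 12, may add at the vinylogous C-6 or the hindered C-4 ketone of 12 instead of the lactone carbonyl, the base may enolise the butanoyl side chain instead, or the ring closure may stall at the O-acyl stage. The fallback uses known chemistry, sets out from 3 and comes back at 15, and makes steps 2–6 unnecessary. Compound 3 would be C,C-dimethylated at one ring carbon (MeI, NaOMe, MeOH, 0 °C → rt, the classical dearomatising methylation of acylphloroglucinols) to give butanoylfilicinic acid F1. This would be aminomethylated at its only free ring carbon with CH2(NMe2)2 to the Mannich base F2. Heating F2 with an excess of 3 in 1,4-dioxane (Mannich-base alkylation) would give 15.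

2. Step 10. Reversible benzyl transfer at 80 °C (fragmentation and recombination of the methylene bridges, or ipso attack with loss of an aminomethyl group) may scramble the chain, and the second alkylation may remain incomplete. The fallback changes the last bond formed, sets out from 15 and comes back at 20. Compound 15 would be aminomethylated at its free aromatic carbon with CH2(NMe2)2 to the Mannich base F3. F3 would be heated with an excess of 3 to give the trimer F4, which has one free aromatic carbon. F4 would be dimerised through the central bridge with 0.5 equiv of aqueous CH2O in dilute aqueous KOH at 0 °C (the conditions of step 8) to give 20.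

3. Step 2. Addition of the deactivated arene to acrylic acid may be sluggish, ring closure may take the acylative course to a chroman-4-one, or a second hydroarylation may occur. The fallback sets out from 3 and comes back at 6. Compound 3 would be condensed with ethyl propiolate (ZnCl2, 100 °C, Pechmann-type coumarin synthesis) to give 6-butanoyl-5,7-dihydroxycoumarin F5. Hydrogenation of the lactone C=C of F5 (H2, palladium on carbon, EtOAc, rt) would give 6.

**Further compounds**
F1 | step 7 | 2-butanoyl-3,5-dihydroxy-4,4-dimethylcyclohexa-2,5-dien-1-one (butanoylfilicinic acid) | CCCC(=O)C1=C(O)C(C)(C)C(O)=CC1=O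
F2 | step 7 | 2-butanoyl-6-(dimethylaminomethyl)-3,5-dihydroxy-4,4-dimethylcyclohexa-2,5-dien-1-one | CCCC(=O)C1=C(O)C(C)(C)C(O)=C(CN(C)C)C1=O
F3 | step 10 | 2-butanoyl-6-{[3-butanoyl-5-(dimethylaminomethyl)-2,4,6-trihydroxyphenyl]methyl}-3,5-dihydroxy-4,4-dimethylcyclohexa-2,5-dien-1-one | CCCC(=O)C1=C(O)C(C)(C)C(O)=C(Cc2c(O)c(CN(C)C)c(O)c(C(=O)CCC)c2O)C1=O
F4 | step 10 | trimer: end ring–CH2–aryl–CH2–aryl with one free aromatic carbon | CCCC(=O)C1=C(O)C(C)(C)C(O)=C(Cc2c(O)c(Cc3c(O)cc(O)c(C(=O)CCC)c3O)c(O)c(C(=O)CCC)c2O)C1=O
F5 | step 2 | 6-butanoyl-5,7-dihydroxy-2H-chromen-2-one | CCCC(=O)c1c(O)cc2OC(=O)C=Cc2c1O
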